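**Retrosynthetic overview**

1. Stereocentres and carbocycle: arene 1 is dearomatised by asymmetric transfer hydrogenation of its triketo tautomer (→ 2) and fixed as enaminodione 3. The benzene ring of 1 becomes the carbocycle and C6/C7 are set here.
2. Ester C–O bond: orcinol 4 → (5) → 6 → 7 → 8 → (9) supplies the protected orsellinoyl unit, which is joined to 3 to give 10.
3. C4a–C4 bond: alkyne 11, as acetylides 12 and 13, adds to the less hindered ring ketone of 10; loss of water and Me2NH from carbinol 14 gives ynenal 15.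
4. O2–C3 bond (pyran, the only ring built, closed after the carbocycle): aldehyde reduction to 16 and 6-endo-dig hydroalkoxylation give 17.
5. Global acidolysis of 17 gives target 18. Ring order: carbocycle (inherited from 1) → pyran; the orsellinate ring is carried intact from 4.

Assumption: aldehyde 1 and alkyne 11 are bought as catalogue compounds (1 is otherwise one Vilsmeier–Haack formylation from 2,4,6-trihydroxytoluene).

**Route**

Step 1
Reactants: 1 2,4,6-trihydroxy-3-methylbenzaldehyde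
Product: 3 (4R,5R)-2-[(dimethylamino)methylidene]-5-hydroxy-4-methylcyclohexane-1,3-dione, via hydroxymethylidene dione 2 (not isolated)
Conditions: RuCl[(R,R)-TsDPEN](p-cymene) (2 mol %), HCO2Na (5 equiv), aq. NaHCO3 (pH 8)/MeOH 4:1, argon, 40 °C; then Me2NH·HCl (1.5 equiv), pH 6–7, 40 °C
Reagents that add atoms: dimethylamine hydrochloride, CNC.Cl
Why: Proposed new method: in weakly basic water 1 equilibrates with its cyclohexane-1,3,5-trione tautomer, whose formyl group and two flanking carbonyls form an inert tricarbonyl enolate, so the only isolated ketone is the carbonyl para to the formyl group, flanked by CH2 and a rapidly enolising CH(CH3); Noyori–Ikariya transfer hydrogenation of that ketone with dynamic kinetic resolution delivers hydride anti to the methyl group (cis alcohol) while the chiral ligand selects the (4R) epimer, giving (4R,5R)-2, which is fixed against dehydrative re-aromatisation by condensing its formyl group with dimethylamine; the closest known reactions are the NaBH4 (and NADPH-enzyme) reduction of phloroglucinol to dihydrophloroglucinol and transfer-hydrogenative dynamic kinetic resolution of 2-substituted 1,3-dicarbonyl ketones, and the (S,S) ligand is used instead if the first run shows the opposite sense of induction.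

Step 2
Reactants: 4 orcinol (5-methylbenzene-1,3-diol)
Product: 6 2,4-dihydroxy-6-methylbenzaldehyde, via aryl iminium salt 5 (not isolated)
Conditions: POCl3 (1.1 equiv), DMF (1.2 equiv), MeCN, 0 → 23 °C; then H2O, 50 °C
Reagents that add atoms: N,N-dimethylformamide, CN(C)C=O (formyl C–H); water, O (formyl oxygen)
Why: Vilsmeier–Haack formylation; the chloroiminium ion attacks the position ortho to methyl and ortho/para to the two hydroxyls rather than the more hindered position between them, and hydrolysis of 5 gives the aldehyde.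

Step 3
Reactants: 6 2,4-dihydroxy-6-methylbenzaldehyde
Product: 7 2,4-bis[(4-methoxyphenyl)methoxy]-6-methylbenzaldehyde
Conditions: 4-methoxybenzyl chloride (2.4 equiv), K2CO3, DMF, 70 °C
Reagents that add atoms: 4-methoxybenzyl chloride, COc1ccc(CCl)cc1
Why: Williamson ether synthesis; carbonate in warm DMF alkylates both phenols, including the hydrogen-bonded ortho one.

Step 4
Reactants: 7 2,4-bis[(4-methoxyphenyl)methoxy]-6-methylbenzaldehyde
Product: 8 2,4-bis[(4-methoxyphenyl)methoxy]-6-methylbenzoic acid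
Conditions: NaClO2, NaH2PO4, 2-methylbut-2-ene, t-BuOH/THF/H2O, 0 → 23 °C
Reagents that add atoms: sodium chlorite, [Na+].[O-]Cl=O
Why: Pinnick oxidation of the hindered aryl aldehyde; 2-methylbut-2-ene removes HOCl so the electron-rich rings are not chlorinated.

Step 5
Reactants: 3 (4R,5R)-2-[(dimethylamino)methylidene]-5-hydroxy-4-methylcyclohexane-1,3-dione; 8 2,4-bis[(4-methoxyphenyl)methoxy]-6-methylbenzoic acid
Product: 10 (1R,2R)-4-[(dimethylamino)methylidene]-2-methyl-3,5-dioxocyclohexyl 2,4-bis[(4-methoxyphenyl)methoxy]-6-methylbenzoate, via acid chloride 9 (not isolated)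
Conditions: 8, 1-chloro-N,N,2-trimethylprop-1-en-1-amine, CH2Cl2, 0 → 23 °C; then 3, Et3N, DMAP (0.3 equiv), CH2Cl2, 23 → 40 °C
Reagents that add atoms: none
Why: Neutral acid-chloride formation with the α-chloroenamine spares the PMB ethers, and DMAP-catalysed O-acylation of the secondary alcohol proceeds with retention at the carbinol carbon; the vinylogous-amide carbonyls of 3 acidify the α-hydrogens too little for β-elimination.

Step 6
Reactants: 10 (1R,2R)-4-[(dimethylamino)methylidene]-2-methyl-3,5-dioxocyclohexyl 2,4-bis[(4-methoxyphenyl)methoxy]-6-methylbenzoate; 11 tert-butyl pent-4-ynoate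
Product: 15 (1R,2R)-5-(5-tert-butoxy-5-oxopent-1-yn-1-yl)-4-formyl-2-methyl-3-oxocyclohex-4-en-1-yl 2,4-bis[(4-methoxyphenyl)methoxy]-6-methylbenzoate, via lithium acetylide 12 (not isolated), via cerium acetylide 13 (not isolated), via tertiary carbinol 14 (not isolated)
Conditions: 11, n-BuLi, THF, −78 °C; CeCl3 (anhydrous), −78 °C; then 10, THF, −78 °C; 1 M aq. HCl, THF, 0 °C
Reagents that add atoms: water, O (aldehyde oxygen after iminium hydrolysis; the hydroxyl oxygen of 14 leaves as water)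
Why: Organocerium 1,2-addition: the hard, weakly basic acetylide adds to the ring ketone flanked by CH2 (the other is shielded by the methyl-bearing methine and the cis aroyloxy group), and acid then expels water and dimethylamine from the vinylogous hemiaminal (carbonyl transposition of an α-aminomethylidene ketone) to unveil the enal without touching C1/C2.

Step 7
Reactants: 15 (1R,2R)-5-(5-tert-butoxy-5-oxopent-1-yn-1-yl)-4-formyl-2-methyl-3-oxocyclohex-4-en-1-yl 2,4-bis[(4-methoxyphenyl)methoxy]-6-methylbenzoate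
Product: 17 tert-butyl 3-[(6R,7R)-6-({2,4-bis[(4-methoxyphenyl)methoxy]-6-methylbenzoyl}oxy)-7-methyl-8-oxo-5,6,7,8-tetrahydro-1H-isochromen-3-yl]propanoate, via allylic alcohol 16 (not isolated)
Conditions: i-Bu2AlH (1.05 equiv), CH2Cl2, −78 °C; aq. potassium sodium tartrate; then AgOTf (5 mol %), CH2Cl2, 23 °C
Reagents that add atoms: none
Why: i-Bu2AlH reduces the aldehyde 1,2 much faster than the hindered enone carbonyl or the esters at −78 °C, and silver-catalysed 6-endo-dig hydroalkoxylation closes the pyran because the attacked alkyne carbon is the δ-position of the ynenone; no stereocentre is involved.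

Step 8
Reactants: 17 tert-butyl 3-[(6R,7R)-6-({2,4-bis[(4-methoxyphenyl)methoxy]-6-methylbenzoyl}oxy)-7-methyl-8-oxo-5,6,7,8-tetrahydro-1H-isochromen-3-yl]propanoate
Product: 18 3-[(6R,7R)-6-[(2,4-dihydroxy-6-methylbenzoyl)oxy]-7-methyl-8-oxo-5,6,7,8-tetrahydro-1H-isochromen-3-yl]propanoic acid
Conditions: CF3CO2H/CH2Cl2 1:4, anisole (10 equiv), 0 °C
Reagents that add atoms: none
Why: Acidolysis: both PMB ethers and the tert-butyl ester ionise and anisole traps the benzyl cations (Friedel–Crafts), while the push–pull dienone is only reversibly O-protonated and C6/C7 are untouched at 0 °C.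

**Compound list**

1 | 2,4,6-trihydroxy-3-methylbenzaldehyde | Cc1c(O)cc(O)c(C=O)c1O | starting material
2 | (4R,5R)-5-hydroxy-2-(hydroxymethylidene)-4-methylcyclohexane-1,3-dione (enol form of the 2-formyl dione, sodium enolate in the flask, not isolated) | O[C@@H]1CC(=O)C(=CO)C(=O)[C@@H]1C | intermediate
3 | (4R,5R)-2-[(dimethylamino)methylidene]-5-hydroxy-4-methylcyclohexane-1,3-dione (push–pull exocyclic C=C, geometry not fixed) | O[C@@H]1CC(=O)C(=CN(C)C)C(=O)[C@@H]1C | intermediate
4 | orcinol (5-methylbenzene-1,3-diol) | Cc1cc(O)cc(O)c1 | starting material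
5 | [(2,4-dihydroxy-6-methylphenyl)methylidene]dimethylazanium chloride (not isolated) | C[N+](C)=Cc1c(C)cc(O)cc1O.[Cl-] | intermediate
6 | 2,4-dihydroxy-6-methylbenzaldehyde | Cc1cc(O)cc(O)c1C=O | intermediate
7 | 2,4-bis[(4-methoxyphenyl)methoxy]-6-methylbenzaldehyde | Cc1cc(OCc2ccc(OC)cc2)cc(OCc2ccc(OC)cc2)c1C=O | intermediate
8 | 2,4-bis[(4-methoxyphenyl)methoxy]-6-methylbenzoic acid | Cc1cc(OCc2ccc(OC)cc2)cc(OCc2ccc(OC)cc2)c1C(=O)O | intermediate
9 | 2,4-bis[(4-methoxyphenyl)methoxy]-6-methylbenzoyl chloride (not isolated) | Cc1cc(OCc2ccc(OC)cc2)cc(OCc2ccc(OC)cc2)c1C(=O)Cl | intermediate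
10 | (1R,2R)-4-[(dimethylamino)methylidene]-2-methyl-3,5-dioxocyclohexyl 2,4-bis[(4-methoxyphenyl)methoxy]-6-methylbenzoate | Cc1cc(OCc2ccc(OC)cc2)cc(OCc2ccc(OC)cc2)c1C(=O)O[C@@H]1CC(=O)C(=CN(C)C)C(=O)[C@@H]1C | intermediate
11 | tert-butyl pent-4-ynoate | C#CCCC(=O)OC(C)(C)C | starting material
12 | tert-butyl 5-lithiopent-4-ynoate (not isolated) | [Li]C#CCCC(=O)OC(C)(C)C | intermediate
13 | tert-butyl 5-(dichlorocerio)pent-4-ynoate (not isolated) | Cl[Ce](Cl)C#CCCC(=O)OC(C)(C)C | intermediate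
14 | (1R,2R)-5-(5-tert-butoxy-5-oxopent-1-yn-1-yl)-4-[(dimethylamino)methylidene]-5-hydroxy-2-methyl-3-oxocyclohexyl 2,4-bis[(4-methoxyphenyl)methoxy]-6-methylbenzoate (both C5 epimers, not isolated) | Cc1cc(OCc2ccc(OC)cc2)cc(OCc2ccc(OC)cc2)c1C(=O)O[C@@H]1CC(O)(C#CCCC(=O)OC(C)(C)C)C(=CN(C)C)C(=O)[C@@H]1C | intermediate
15 | (1R,2R)-5-(5-tert-butoxy-5-oxopent-1-yn-1-yl)-4-formyl-2-methyl-3-oxocyclohex-4-en-1-yl 2,4-bis[(4-methoxyphenyl)methoxy]-6-methylbenzoate | Cc1cc(OCc2ccc(OC)cc2)cc(OCc2ccc(OC)cc2)c1C(=O)O[C@@H]1CC(C#CCCC(=O)OC(C)(C)C)=C(C=O)C(=O)[C@@H]1C | intermediate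
16 | (1R,2R)-5-(5-tert-butoxy-5-oxopent-1-yn-1-yl)-4-(hydroxymethyl)-2-methyl-3-oxocyclohex-4-en-1-yl 2,4-bis[(4-methoxyphenyl)methoxy]-6-methylbenzoate (not isolated) | Cc1cc(OCc2ccc(OC)cc2)cc(OCc2ccc(OC)cc2)c1C(=O)O[C@@H]1CC(C#CCCC(=O)OC(C)(C)C)=C(CO)C(=O)[C@@H]1C | intermediate
17 | tert-butyl 3-[(6R,7R)-6-({2,4-bis[(4-methoxyphenyl)methoxy]-6-methylbenzoyl}oxy)-7-methyl-8-oxo-5,6,7,8-tetrahydro-1H-isochromen-3-yl]propanoate | Cc1cc(OCc2ccc(OC)cc2)cc(OCc2ccc(OC)cc2)c1C(=O)O[C@@H]1CC2=C(COC(CCC(=O)OC(C)(C)C)=C2)C(=O)[C@@H]1C | intermediate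
18 | 3-[(6R,7R)-6-[(2,4-dihydroxy-6-methylbenzoyl)oxy]-7-methyl-8-oxo-5,6,7,8-tetrahydro-1H-isochromen-3-yl]propanoic acid (6-acyloxy and 7-methyl cis) | Cc1cc(O)cc(O)c1C(=O)O[C@@H]1CC2=C(COC(CCC(=O)O)=C2)C(=O)[C@@H]1C | target

**Step count and risks**

Total: 8 steps. Longest linear sequence: 7 steps (4 → 6 → 7 → 8 → 10 → 15 → 17 → 18); the branch from 1 is 5 steps.

Step 1 is the most uncertain step: rate, chemoselectivity against the aldehyde and the sense of enantio-induction are all unproven. The fallback sets out from 1 and returns at 3, replacing catalytic induction by resolution. NaBH4 in aqueous NaHCO3 at 0–23 °C (the stoichiometric reduction that turns phloroglucinol into dihydrophloroglucinol) gives racemic cis hydroxymethylidene dione F1, which is trapped with Me2NH·HCl as racemic enaminodione F2. Candida antarctica lipase B with vinyl acetate in t-BuOMe acetylates the (5R) alcohol (Kazlauskas rule) to (1R,2R)-acetate F3 and leaves the (4S,5S) alcohol F4, which is removed by chromatography. The same lipase in MeOH/t-BuOMe then removes the acetyl group of F3 under neutral conditions and delivers 3.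

Step 6 can fail if the acetylide attacks the aminomethylidene carbon or the wrong ring ketone, or acts as a base. The fallback sets out from 10 and returns at 15, replacing nucleophilic addition by activation and cross-coupling. Oxalyl chloride (CH2Cl2, 0 °C) O-activates the less hindered ring carbonyl of 10 and gives β-chlorovinyl iminium chloride F5. Aqueous NaOAc hydrolyses it to β-chloro enal F6. Sonogashira coupling of F6 with 11 (PdCl2(PPh3)2, CuI, Et3N, THF, 23 °C) gives 15.

Step 8 can fail because the β-aroyloxy ketone of 17 and 18 can aromatise by acid-promoted enolisation and loss of the orsellinate. The fallback sets out from 10 and returns at 18, unmasking before the sensitive ring system exists. CF3CO2H/anisole on the robust enaminodione 10 gives diphenol ester F7. After the phenols are deprotonated with LiN(SiMe3)2, addition of lithium 5-lithiopent-4-ynoate F8 (from pent-4-ynoic acid and 2 n-BuLi) gives carbinol F9, and acidic work-up converts it to ynenal acid F10. Excess i-Bu2AlH at −78 °C gives allylic alcohol F11, and AgOTf then closes the pyran to give 18 with no final acid treatment.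

**Further compounds**

F1 | step 1 | rac-(4R,5R)-5-hydroxy-2-(hydroxymethylidene)-4-methylcyclohexane-1,3-dione (racemate, both enantiomers written) | O[C@@H]1CC(=O)C(=CO)C(=O)[C@@H]1C.O[C@H]1CC(=O)C(=CO)C(=O)[C@H]1C
F2 | step 1 | rac-(4R,5R)-2-[(dimethylamino)methylidene]-5-hydroxy-4-methylcyclohexane-1,3-dione (racemate, both enantiomers written) | O[C@@H]1CC(=O)C(=CN(C)C)C(=O)[C@@H]1C.O[C@H]1CC(=O)C(=CN(C)C)C(=O)[C@H]1C
F3 | step 1 | (1R,2R)-4-[(dimethylamino)methylidene]-2-methyl-3,5-dioxocyclohexyl acetate | CC(=O)O[C@@H]1CC(=O)C(=CN(C)C)C(=O)[C@@H]1C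
F4 | step 1 | (4S,5S)-2-[(dimethylamino)methylidene]-5-hydroxy-4-methylcyclohexane-1,3-dione | O[C@H]1CC(=O)C(=CN(C)C)C(=O)[C@H]1C
F5 | step 6 | (1R,2R)-5-chloro-4-[(dimethyliminio)methyl]-2-methyl-3-oxocyclohex-4-en-1-yl 2,4-bis[(4-methoxyphenyl)methoxy]-6-methylbenzoate chloride | Cc1cc(OCc2ccc(OC)cc2)cc(OCc2ccc(OC)cc2)c1C(=O)O[C@@H]1CC(Cl)=C(C=[N+](C)C)C(=O)[C@@H]1C.[Cl-]
F6 | step 6 | (1R,2R)-5-chloro-4-formyl-2-methyl-3-oxocyclohex-4-en-1-yl 2,4-bis[(4-methoxyphenyl)methoxy]-6-methylbenzoate | Cc1cc(OCc2ccc(OC)cc2)cc(OCc2ccc(OC)cc2)c1C(=O)O[C@@H]1CC(Cl)=C(C=O)C(=O)[C@@H]1C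
F7 | step 8 | (1R,2R)-4-[(dimethylamino)methylidene]-2-methyl-3,5-dioxocyclohexyl 2,4-dihydroxy-6-methylbenzoate | Cc1cc(O)cc(O)c1C(=O)O[C@@H]1CC(=O)C(=CN(C)C)C(=O)[C@@H]1C
F8 | step 8 | lithium 5-lithiopent-4-ynoate | [Li]C#CCCC(=O)[O-].[Li+]
F9 | step 8 | (1R,2R)-5-(4-carboxybut-1-yn-1-yl)-4-[(dimethylamino)methylidene]-5-hydroxy-2-methyl-3-oxocyclohexyl 2,4-dihydroxy-6-methylbenzoate (both C5 epimers) | Cc1cc(O)cc(O)c1C(=O)O[C@@H]1CC(O)(C#CCCC(=O)O)C(=CN(C)C)C(=O)[C@@H]1C
F10 | step 8 | (1R,2R)-5-(4-carboxybut-1-yn-1-yl)-4-formyl-2-methyl-3-oxocyclohex-4-en-1-yl 2,4-dihydroxy-6-methylbenzoate | Cc1cc(O)cc(O)c1C(=O)O[C@@H]1CC(C#CCCC(=O)O)=C(C=O)C(=O)[C@@H]1C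
F11 | step 8 | (1R,2R)-5-(4-carboxybut-1-yn-1-yl)-4-(hydroxymethyl)-2-methyl-3-oxocyclohex-4-en-1-yl 2,4-dihydroxy-6-methylbenzoate | Cc1cc(O)cc(O)c1C(=O)O[C@@H]1CC(C#CCCC(=O)O)=C(CO)C(=O)[C@@H]1C
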